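**Retrosynthetic overview**
- Acyl pattern last: the C3 isobutyrate comes from axial-selective opening of a C2/C3 cyclic orthoisobutyrate; the C5 acetate and C6 isobutyrate come from tin-acetal acetylation then acylation of a β-cis-triol made by hydroxyl-directed osmylation of a C5=C6 cyclohexene.
- Key disconnection C1–C7: palladium-catalysed, stereoinvertive allyl–alkenyl coupling of a cyclohexenyl tert-butyl carbonate (ring fragment) with an α-acyloxy alkenyl-B(pin) (side-chain fragment).
- Ring fragment from toluene: enzymatic cis-dihydroxylation, acetonide, epoxidation, hydroxide opening, carbonate.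
- Side-chain fragment from acrolein (as 2-bromoacrolein) and silylated 3-hydroxy-3-methylbutan-2-one: boron aldol, Evans–Tishchenko reduction (C8 isobutyrate and C10 set together), silylation, borylation.
- Ring order: the only ring is the carbocycle, taken intact from toluene; no ring is built, only temporary protecting rings.

Convention (assumed for all names): ring carbons keep the target locants (C1 side chain, C2 OH, C3 O-isobutyryl, C4 methyl carbinol, C5 OAc, C6 O-isobutyryl); side chain is C7 (=CH2), C8, C9, C10, C11; β is the ring face of the C1 side chain, C4-OH, C5-O and C6-O in the target, α the face of C2-O, C3-O and the C4 methyl.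

**Ring fragment**

Step 1
Reactants: 1 toluene
Product: 2 (1S,2R)-3-methylcyclohexa-3,5-diene-1,2-diol
Conditions: E. coli JM109(pDTG601) whole cells (toluene dioxygenase), O2, glucose, phosphate buffer pH 7, 30 °C
Reagents that add atoms: dioxygen, O=O
Why: Enzymatic arene cis-dihydroxylation is enantiospecific at the 2,3-bond and sets C2 and C3 (both α) with the methyl-bearing carbon as the future C4.

Step 2
Reactants: 2 (1S,2R)-3-methylcyclohexa-3,5-diene-1,2-diol
Product: 3 (3aR,7aS)-2,2,4-trimethyl-3a,7a-dihydro-1,3-benzodioxole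
Conditions: 2,2-dimethoxypropane, p-TsOH·H2O (cat.), acetone, 0 °C; used at once
Reagents that add atoms: 2,2-dimethoxypropane, COC(C)(C)OC
Why: Acid-catalysed acetonide formation ties the cis-diol into a dioxolane that blocks the α face and stops aromatisation.

Step 3
Reactants: 3 diene acetonide
Product: 4 vinyl epoxide (C4,C5-β-epoxide; C6=C1 alkene kept)
Conditions: mCPBA, CH2Cl2 / pH 8 phosphate buffer, 0 °C
Reagents that add atoms: mCPBA, O=C(OO)c1cccc(Cl)c1
Why: Prilezhaev epoxidation takes the more electron-rich trisubstituted C4=C5 alkene from the β face, anti to the neighbouring acetonide oxygen, which sets C4 (oxygen β, methyl α).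

Step 4
Reactants: 4 vinyl epoxide
Product: 5 trans-diol (C4 β-OH, C5 α-OH, C2/C3 α-acetonide, C6=C1)
Conditions: KOH, H2O/DMSO (1:1), 85 °C
Reagents that add atoms: water, O
Why: Hydroxide opens the vinyl epoxide by SN2 attack at the allylic secondary carbon C5 (tertiary C4 is inert to SN2), giving the trans-diaxial diol with inversion at C5 and the C4–O bond untouched.

Step 5
Reactants: 5 trans-diol
Product: 6 allylic tert-butyl carbonate (C5 α-OBoc, C4 β-OH free)
Conditions: Boc2O (1.1 equiv), DMAP (cat.), CH2Cl2, 0 °C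
Reagents that add atoms: di-tert-butyl dicarbonate, CC(C)(C)OC(=O)OC(=O)OC(C)(C)C
Why: DMAP-catalysed carbonate formation occurs only at the secondary allylic hydroxyl because the tertiary C4 carbinol is too hindered, giving the leaving group for π-allyl chemistry.

**Side-chain fragment**

Step 6
Reactants: 7 3-hydroxy-3-methylbutan-2-one
Product: 8 3-methyl-3-(triethylsilyloxy)butan-2-one
Conditions: TESOTf, 2,6-lutidine, CH2Cl2, −78 → 0 °C
Reagents that add atoms: triethylsilyl triflate, CC[Si](CC)(CC)OS(=O)(=O)C(F)(F)F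
Why: Silyl triflate silylation of the tertiary alcohol (2,6-lutidine is too weak to form the enol silane) leaves a ketone that can enolise only on the methyl side.

Step 7
Reactants: 9 acrolein
Product: 11 2-bromoprop-2-enal, via 2,3-dibromopropanal 10 (not isolated)
Conditions: Br2, CH2Cl2, −78 °C; then Et3N, −78 → 0 °C; distil
Reagents that add atoms: bromine, BrBr
Why: Bromination of the alkene followed by amine-induced E1cB loss of HBr (bromination–dehydrobromination) gives the α-bromo enal.

Step 8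
Reactants: 8 3-methyl-3-(triethylsilyloxy)butan-2-one + 11 2-bromoprop-2-enal
Product: 14 (5S)-6-bromo-5-hydroxy-2-methyl-2-(triethylsilyloxy)hept-6-en-3-one, via boron enolate 12 (not isolated), via boron aldolate 13 (not isolated)
Conditions: B-chlorodiisopinocampheylborane [Ipc2BCl, the enantiomer that furnishes (5S)-14], Et3N, Et2O, −78 → 0 °C; 11, −78 °C; then H2O2, pH 7 buffer, MeOH
Reagents that add atoms: none
Why: Paterson boron aldol in which the Ipc2B enolate forms only on the methyl side and adds 1,2 to the enal on the Si face of the aldehyde, setting C8 as S (expect about 80–90% ee, sense to be confirmed by Mosher analysis; the antipode is removed as a diastereomer after step 12).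

Step 9
Reactants: 14 (5S)-β-hydroxy ketone
Product: 15 (3S,5S)-2-bromo-5-hydroxy-6-methyl-6-(triethylsilyloxy)hept-1-en-3-yl 2-methylpropanoate
Conditions: isobutyraldehyde (6 equiv), SmI2 (0.3 equiv, premixed with the aldehyde), THF, −10 °C
Reagents that add atoms: isobutyraldehyde, CC(C)C=O
Why: Evans–Tishchenko reduction, in which the samarium-bound hemiacetal of the C8 hydroxyl delivers hydride intramolecularly to the ketone through a chair transition state, sets C10 (S, 1,3-anti) and leaves the isobutyrate on the C8 oxygen.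

Step 10
Reactants: 15 hydroxy ester
Product: 16 (3S,5S)-2-bromo-6-methyl-6-(triethylsilyloxy)-5-(triisopropylsilyloxy)hept-1-en-3-yl 2-methylpropanoate
Conditions: TIPSOTf, 2,6-lutidine, CH2Cl2, 0 °C → rt
Reagents that add atoms: triisopropylsilyl triflate, CC(C)[Si](C(C)C)(C(C)C)OS(=O)(=O)C(F)(F)F
Why: Silyl triflate silylation of the hindered secondary alcohol; TIPS is chosen because it survives the later aqueous acid and blocks 1,3-acyl migration.

Step 11
Reactants: 16 alkenyl bromide
Product: 17 (3S,5S)-6-methyl-2-(4,4,5,5-tetramethyl-1,3,2-dioxaborolan-2-yl)-6-(triethylsilyloxy)-5-(triisopropylsilyloxy)hept-1-en-3-yl 2-methylpropanoate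
Conditions: B2pin2, PdCl2(PPh3)2 (3 mol %), PPh3 (6 mol %), KOPh, toluene, 50 °C
Reagents that add atoms: bis(pinacolato)diboron, CC1(C)OB(OC1(C)C)B1OC(C)(C)C(C)(C)O1
Why: Miyaura borylation of an alkenyl bromide under weak-base conditions that tolerate esters; oxidative addition to C–Br is faster than ionisation of the secondary allylic isobutyrate in toluene.

**Fragment union and end game**

Step 12
Reactants: 6 allylic tert-butyl carbonate + 17 alkenyl-B(pin)
Product: 18 coupled cyclohexene (C1 β-side chain, C2/C3 α-acetonide, C4 β-OH, C5=C6)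
Conditions: Pd2(dba)3 (2.5 mol %), P(2-furyl)3 (10 mol %), THF, 45 °C, no added base
Reagents that add atoms: none
Why: Proposed new method: a base-free, neighbouring-alkoxide-relayed Suzuki–Miyaura allyl–alkenyl coupling. Zerovalent palladium ionises the α-carbonate with inversion (palladium on the β face), the tert-butoxide released with CO2 deprotonates the β C4-OH, that alkoxide binds the boron of 17 and hands the hindered alkenyl group to palladium on the same face, and reductive elimination at the less hindered allyl terminus C1 (C5 is neopentyl) forms C1–C7 with the side chain β (net anti-SN2′); the tert-butyl carbonate ionises far faster than the allylic isobutyrate. Closest known reaction type: neutral palladium-catalysed coupling of allylic carbonates with aryl- or alkenylboron reagents (net inversion) and hydroxyl-directed transmetalation in Suzuki couplings.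

Step 13
Reactants: 18 coupled cyclohexene
Product: 20 β-cis-triol (C4, C5, C6 β-OH), via osmate ester 19 (not isolated)
Conditions: OsO4 (1.05 equiv), TMEDA (1.1 equiv), CH2Cl2, −78 °C; then ethylenediamine, rt
Reagents that add atoms: osmium tetroxide, O=[Os](=O)(=O)=O
Why: Donohoe hydrogen-bond-directed dihydroxylation, in which the pseudoaxial C4-OH binds the OsO4·TMEDA complex and delivers it to the β face of C5=C6 (sets C5 and C6); the exocyclic alkene has no hydrogen-bond donor, is flanked by two branched carbons and is deactivated by the allylic ester.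

Step 14
Reactants: 20 β-cis-triol
Product: 22 C5 acetate (C6 β-OH and C4 β-OH free), via stannylene acetal 21 (not isolated)
Conditions: Bu2SnO, toluene, reflux (Dean–Stark); then AcCl, 0 °C
Reagents that add atoms: acetyl chloride, CC(=O)Cl
Why: Stannylene-acetal-mediated regioselective acylation, which activates the equatorial oxygen of a cis axial/equatorial diol; C5-O is the only equatorial oxygen and is flanked by the axial C4 and C6 oxygens.

Step 15
Reactants: 22 C5 acetate
Product: 23 C5 acetate C6 isobutyrate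
Conditions: isobutyryl chloride, pyridine, DMAP (cat.), CH2Cl2, 0 °C → rt
Reagents that add atoms: isobutyryl chloride, CC(C)C(=O)Cl
Why: DMAP-catalysed acylation of the remaining axial secondary hydroxyl; the tertiary C4-OH does not react and acetyl migration from equatorial C5 to axial C6 is uphill.

Step 16
Reactants: 23 C5 acetate C6 isobutyrate
Product: 24 C2/C3 diol (C10 OTIPS kept, C11 OH free)
Conditions: TFA/H2O (4:1), CH2Cl2, 0 °C
Reagents that add atoms: none
Why: Acid-catalysed acetal hydrolysis removes the ring acetonide and the tertiary TES ether, while the hindered secondary TIPS ether and the four esters survive.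

Step 17
Reactants: 24 C2/C3 diol
Product: 27 CNP0348997.1, via cyclic orthoester 25 (not isolated), via silyl ether 26 (not isolated)
Conditions: trimethyl orthoisobutyrate (1.5 equiv), PPTS (cat.), CH2Cl2, rt; then 48% aq. HF, MeCN, 0 °C → rt
Reagents that add atoms: trimethyl orthoisobutyrate, COC(OC)(OC)C(C)C; water, O
Why: Cyclic orthoester formation on the only cis-vicinal diol, then stereoelectronically controlled hydrolysis of the dioxolan-2-ylium ion (axial-ester rule of orthoester opening) puts the isobutyrate on axial C3-O and frees equatorial C2-OH; aqueous HF then cleaves the TIPS ether.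

**Compound list**

1 | toluene | Cc1ccccc1 | starting material
2 | (1S,2R)-3-methylcyclohexa-3,5-diene-1,2-diol | CC1=CC=C[C@H](O)[C@@H]1O | intermediate
3 | (3aR,7aS)-2,2,4-trimethyl-3a,7a-dihydro-1,3-benzodioxole | CC1=CC=C[C@@H]2OC(C)(C)O[C@H]12 | intermediate
4 | vinyl epoxide: C4,C5-β-epoxide of 3, oxirane anti to the acetonide | C[C@]12O[C@H]1C=C[C@@H]1OC(C)(C)O[C@H]21 | intermediate
5 | trans-diol: C2/C3 α-acetonide, C4 β-OH (α-CH3), C5 α-OH, C6=C1 | C[C@]1(O)[C@H](O)C=C[C@@H]2OC(C)(C)O[C@H]12 | intermediate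
6 | allylic carbonate: 5 with C5 α-O-CO2-t-Bu | C[C@]1(O)[C@H](OC(=O)OC(C)(C)C)C=C[C@@H]2OC(C)(C)O[C@H]12 | intermediate
7 | 3-hydroxy-3-methylbutan-2-one | CC(=O)C(C)(C)O | starting material
8 | 3-methyl-3-(triethylsilyloxy)butan-2-one | CC(=O)C(C)(C)O[Si](CC)(CC)CC | intermediate
9 | acrolein | C=CC=O | starting material
10 | 2,3-dibromopropanal (racemic) | O=CC(Br)CBr | intermediate (not isolated)
11 | 2-bromoprop-2-enal | C=C(Br)C=O | intermediate
12 | boron enolate: diisopinocampheylboron enolate of 8 (the SMILES of 12 and 13 omit the stereocentres of the Ipc groups) | C=C(OB(C1CC2CC(C1C)C2(C)C)C1CC2CC(C1C)C2(C)C)C(C)(C)O[Si](CC)(CC)CC | intermediate (not isolated)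
13 | boron aldolate: O-diisopinocampheylboryl derivative of 14 | C=C(Br)[C@H](CC(=O)C(C)(C)O[Si](CC)(CC)CC)OB(C1CC2CC(C1C)C2(C)C)C1CC2CC(C1C)C2(C)C | intermediate (not isolated)
14 | (5S)-6-bromo-5-hydroxy-2-methyl-2-(triethylsilyloxy)hept-6-en-3-one | C=C(Br)[C@@H](O)CC(=O)C(C)(C)O[Si](CC)(CC)CC | intermediate
15 | (3S,5S)-2-bromo-5-hydroxy-6-methyl-6-(triethylsilyloxy)hept-1-en-3-yl 2-methylpropanoate | C=C(Br)[C@H](C[C@H](O)C(C)(C)O[Si](CC)(CC)CC)OC(=O)C(C)C | intermediate
16 | (3S,5S)-2-bromo-6-methyl-6-(triethylsilyloxy)-5-(triisopropylsilyloxy)hept-1-en-3-yl 2-methylpropanoate | C=C(Br)[C@H](C[C@H](O[Si](C(C)C)(C(C)C)C(C)C)C(C)(C)O[Si](CC)(CC)CC)OC(=O)C(C)C | intermediate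
17 | (3S,5S)-6-methyl-2-(4,4,5,5-tetramethyl-1,3,2-dioxaborolan-2-yl)-6-(triethylsilyloxy)-5-(triisopropylsilyloxy)hept-1-en-3-yl 2-methylpropanoate | C=C(B1OC(C)(C)C(C)(C)O1)[C@H](C[C@H](O[Si](C(C)C)(C(C)C)C(C)C)C(C)(C)O[Si](CC)(CC)CC)OC(=O)C(C)C | intermediate
18 | coupled cyclohexene: C1 β-side chain (8S,10S; C8 O-isobutyryl, C10 OTIPS, C11 OTES), C2/C3 α-acetonide, C4 β-OH, C5=C6 | C=C([C@@H]1C=C[C@](C)(O)[C@H]2OC(C)(C)O[C@@H]12)[C@H](C[C@H](O[Si](C(C)C)(C(C)C)C(C)C)C(C)(C)O[Si](CC)(CC)CC)OC(=O)C(C)C | intermediate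
19 | osmate ester: C5,C6-β-glycolate of hexavalent osmium from 18, TMEDA bound to osmium | C=C([C@@H]1[C@@H]3O[Os](=O)(=O)O[C@@H]3[C@](C)(O)[C@H]2OC(C)(C)O[C@@H]12)[C@H](C[C@H](O[Si](C(C)C)(C(C)C)C(C)C)C(C)(C)O[Si](CC)(CC)CC)OC(=O)C(C)C.CN(C)CCN(C)C | intermediate (not isolated)
20 | β-cis-triol: 18 with C5 β-OH and C6 β-OH | C=C([C@@H]1[C@H](O)[C@H](O)[C@](C)(O)[C@H]2OC(C)(C)O[C@@H]12)[C@H](C[C@H](O[Si](C(C)C)(C(C)C)C(C)C)C(C)(C)O[Si](CC)(CC)CC)OC(=O)C(C)C | intermediate
21 | stannylene acetal: C5,C6-O-dibutylstannylene of 20 | C=C([C@@H]1[C@@H]3O[Sn](CCCC)(CCCC)O[C@@H]3[C@](C)(O)[C@H]2OC(C)(C)O[C@@H]12)[C@H](C[C@H](O[Si](C(C)C)(C(C)C)C(C)C)C(C)(C)O[Si](CC)(CC)CC)OC(=O)C(C)C | intermediate (not isolated)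
22 | C5 acetate of 20 | C=C([C@@H]1[C@H](O)[C@H](OC(C)=O)[C@](C)(O)[C@H]2OC(C)(C)O[C@@H]12)[C@H](C[C@H](O[Si](C(C)C)(C(C)C)C(C)C)C(C)(C)O[Si](CC)(CC)CC)OC(=O)C(C)C | intermediate
23 | C5 acetate C6 isobutyrate of 20 | C=C([C@@H]1[C@H](OC(=O)C(C)C)[C@H](OC(C)=O)[C@](C)(O)[C@H]2OC(C)(C)O[C@@H]12)[C@H](C[C@H](O[Si](C(C)C)(C(C)C)C(C)C)C(C)(C)O[Si](CC)(CC)CC)OC(=O)C(C)C | intermediate
24 | C2/C3 diol: 23 without acetonide and TES (C2 α-OH, C3 α-OH, C11 OH, C10 OTIPS) | C=C([C@@H]1[C@H](OC(=O)C(C)C)[C@H](OC(C)=O)[C@](C)(O)[C@@H](O)[C@H]1O)[C@H](C[C@H](O[Si](C(C)C)(C(C)C)C(C)C)C(C)(C)O)OC(=O)C(C)C | intermediate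
25 | cyclic orthoester: C2,C3-O-(1-methoxy-2-methylpropylidene) derivative of 24 (ortho carbon as a mixture) | C=C([C@@H]1[C@H](OC(=O)C(C)C)[C@H](OC(C)=O)[C@](C)(O)[C@H]2OC(OC)(C(C)C)O[C@@H]12)[C@H](C[C@H](O[Si](C(C)C)(C(C)C)C(C)C)C(C)(C)O)OC(=O)C(C)C | intermediate (not isolated)
26 | silyl ether: C10 O-TIPS ether of the target | C=C([C@@H]1[C@H](OC(=O)C(C)C)[C@H](OC(C)=O)[C@](C)(O)[C@@H](OC(=O)C(C)C)[C@H]1O)[C@H](C[C@H](O[Si](C(C)C)(C(C)C)C(C)C)C(C)(C)O)OC(=O)C(C)C | intermediate (not isolated)
27 | CNP0348997.1: ring 1S,2S,3S,4R,5S,6S (target locants), side chain 8S,10S | C=C([C@H]1[C@H](O)[C@H](OC(=O)C(C)C)[C@@](C)(O)[C@@H](OC(C)=O)[C@H]1OC(=O)C(C)C)[C@H](C[C@H](O)C(C)(C)O)OC(=O)C(C)C | target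

**Totals**
Total step count: 17.
Longest linear sequence: 11 steps (1–5, then 12–17; the side-chain line 7–11, then 12–17, is equally long).

**Three steps most likely to fail**

Step 12 (the proposed new coupling). Risks are slow transmetalation of the hindered α-branched alkenyl-B(pin) and β-hydride loss from the π-allyl complex to a diene. The fallback uses known chemistry and sets out from bromide 16 and carbonate 6. Bromide 16 is treated with hexamethylditin and Pd(PPh3)4 (toluene, 80 °C) to give the alkenyltrimethylstannane F1. F1 and 6 are then joined by a classical Stille allyl–alkenyl coupling (Pd2(dba)3, AsPh3, DMF, 50 °C), which goes with inversion at the allylic carbon and at the less hindered allyl terminus. It comes back to the route at 18, and boronate 17 is not needed.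

Step 13 (directed osmylation). Risks are attack on the α face or on the exocyclic alkene. The fallback sets out from 18 and replaces osmium by a Woodward-type sequence. VO(acac)2 and t-BuOOH (CH2Cl2, 0 °C) epoxidise only the allylic-alcohol alkene, syn to C4-OH, to give the β-epoxide F2. MgBr2·OEt2 (Et2O, 0 °C) opens it to the trans-bromohydrin F3 (C6 α-Br, C5 β-OH; the other regioisomer converges to the same product). Isobutyryl chloride, pyridine and DMAP give the bromo isobutyrate F4. AgOTf with 2,6-di-tert-butyl-4-methylpyridine in wet MeCN displaces the bromide through the neighbouring ester, and the cis-acyloxonium ion hydrolyses to the hydroxy isobutyrate F5 (axial C6 ester, equatorial C5 β-OH). Ac2O, DMAP and pyridine then give 23, where it comes back to the route (20 and 22 are bypassed).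

Step 17 (axial-selective orthoester opening). Risks are the wrong regiochemistry or C3-to-C2 acyl migration. The fallback sets out from 24. TESCl and imidazole (DMF, −20 °C) silylate the less hindered equatorial C2 hydroxyl to give the C2 triethylsilyl ether F6. Isobutyryl chloride, DMAP and pyridine (40 °C) acylate the axial C3 hydroxyl to give the silyl ether isobutyrate F7. 48% aq. HF in MeCN removes both silyl groups and the route is rejoined at 27.

**Further compounds**

F1 | step 12 | (3S,5S)-6-methyl-6-(triethylsilyloxy)-5-(triisopropylsilyloxy)-2-(trimethylstannyl)hept-1-en-3-yl 2-methylpropanoate | C=C([Sn](C)(C)C)[C@H](C[C@H](O[Si](C(C)C)(C(C)C)C(C)C)C(C)(C)O[Si](CC)(CC)CC)OC(=O)C(C)C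
F2 | step 13 | C5,C6-β-epoxide of 18 | C=C([C@@H]1[C@@H]3O[C@@H]3[C@](C)(O)[C@H]2OC(C)(C)O[C@@H]12)[C@H](C[C@H](O[Si](C(C)C)(C(C)C)C(C)C)C(C)(C)O[Si](CC)(CC)CC)OC(=O)C(C)C
F3 | step 13 | trans-bromohydrin: C6 α-Br, C5 β-OH | C=C([C@@H]1[C@@H](Br)[C@H](O)[C@](C)(O)[C@H]2OC(C)(C)O[C@@H]12)[C@H](C[C@H](O[Si](C(C)C)(C(C)C)C(C)C)C(C)(C)O[Si](CC)(CC)CC)OC(=O)C(C)C
F4 | step 13 | bromo isobutyrate: C6 α-Br, C5 β-O-isobutyryl | C=C([C@@H]1[C@@H](Br)[C@H](OC(=O)C(C)C)[C@](C)(O)[C@H]2OC(C)(C)O[C@@H]12)[C@H](C[C@H](O[Si](C(C)C)(C(C)C)C(C)C)C(C)(C)O[Si](CC)(CC)CC)OC(=O)C(C)C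
F5 | step 13 | hydroxy isobutyrate: C6 β-O-isobutyryl, C5 β-OH | C=C([C@@H]1[C@H](OC(=O)C(C)C)[C@H](O)[C@](C)(O)[C@H]2OC(C)(C)O[C@@H]12)[C@H](C[C@H](O[Si](C(C)C)(C(C)C)C(C)C)C(C)(C)O[Si](CC)(CC)CC)OC(=O)C(C)C
F6 | step 17 | C2 triethylsilyl ether of 24 | C=C([C@@H]1[C@H](OC(=O)C(C)C)[C@H](OC(C)=O)[C@](C)(O)[C@@H](O)[C@H]1O[Si](CC)(CC)CC)[C@H](C[C@H](O[Si](C(C)C)(C(C)C)C(C)C)C(C)(C)O)OC(=O)C(C)C
F7 | step 17 | C2 triethylsilyl ether C3 isobutyrate of 24 | C=C([C@@H]1[C@H](OC(=O)C(C)C)[C@H](OC(C)=O)[C@](C)(O)[C@@H](OC(=O)C(C)C)[C@H]1O[Si](CC)(CC)CC)[C@H](C[C@H](O[Si](C(C)C)(C(C)C)C(C)C)C(C)(C)O)OC(=O)C(C)C
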